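**Retrosynthetic overview**
1. The last step is a global hydrogenation. It removes both benzyl ethers and turns an allyl arm into the n-propyl arm, so the two near-identical alkyl arms are distinguished earlier as allyl versus long chain.
2. The ester C–O bond and ring A (the resorcylate) disconnect together to a diketo-dioxinone (acylketene source) and an O-boryl homoallylic alkoxide, which are joined and aromatised in one flask.
3. The stereocentre and its C–C bond come from a chiral-phosphoric-acid-catalysed allylboration of achiral 8-aryloctanal with allyl-Bpin.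
4. The aryloctanal comes from linear hydroformylation of a heptenylarene, itself made by copper-catalysed benzyl bromide/hexenyl Grignard coupling. The diketo-dioxinone comes from two Claisen acylations of 2,2,6-trimethyldioxinone.
5. Ring order: ring B (the alkylresorcinol) and the dioxinone ring are bought. Ring A is the only ring formed, in step 5.

Assumption: (R)-TRIP is taken to deliver allyl to the Re face of the unbranched aldehyde, as it does for the aldehyde classes where its sense of induction is established. If a hydrolysed aliquot shows the opposite sense, (S)-TRIP is used.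

**Step 1**
Reactants: 1 1,3-bis(benzyloxy)-5-(bromomethyl)benzene; 2 6-bromohex-1-ene
Product: 4 1,3-bis(benzyloxy)-5-(hept-6-en-1-yl)benzene, via hex-5-enylmagnesium bromide 3 (not isolated)
Conditions: 2 (1.3 equiv), Mg, THF, 25 °C; then 1, Li2CuCl4 (3 mol %), THF, −10 °C to rt
Reagents that add atoms: 6-bromohex-1-ene (2), C=CCCCCBr
Why: Copper-catalysed Kochi-type sp3–sp3 cross-coupling of a primary alkyl Grignard reagent with a reactive benzylic bromide is fast at low temperature and spares the alkene and benzyl ethers, and any cyclopentylmethyl by-product from radical cyclisation during Grignard formation has no alkene and is separated after step 2.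

**Step 2**
Reactants: 4 1,3-bis(benzyloxy)-5-(hept-6-en-1-yl)benzene; 5 carbon monoxide
Product: 6 8-[3,5-bis(benzyloxy)phenyl]octanal
Conditions: Rh(acac)(CO)2 (0.5 mol %), BiPhePhos (1 mol %), CO/H2 (1:1, 10 bar), PhMe, 70 °C
Reagents that add atoms: carbon monoxide (5), [C-]#[O+]
Why: In this linear-selective hydroformylation the wide-bite-angle bisphosphite enforces anti-Markovnikov Rh–H insertion, so the terminal alkene gains one carbon as the unbranched aldehyde while the aryl benzyl ethers are inert.

**Step 3**
Reactants: 7 2,2,6-trimethyl-4H-1,3-dioxin-4-one; 8 acetyl chloride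
Product: 10 2,2-dimethyl-6-(2-oxopropyl)-4H-1,3-dioxin-4-one, via lithium dienolate 9 (not isolated)
Conditions: LiN(SiMe3)2, THF, −78 °C; AcCl (0.5 equiv), −78 to −20 °C; 1 M HCl
Reagents that add atoms: acetyl chloride (8), CC(=O)Cl
Why: γ-Deprotonation gives the cross-conjugated lithium dienolate, which undergoes Claisen-type C-acylation at the exocyclic carbon, and the second equivalent of dienolate absorbs the more acidic product.

**Step 4**
Reactants: 10 2,2-dimethyl-6-(2-oxopropyl)-4H-1,3-dioxin-4-one; 11 methyl dodecanoate
Product: 13 2,2-dimethyl-6-(2,4-dioxopentadecyl)-4H-1,3-dioxin-4-one, via dilithio dianion 12 (not isolated)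
Conditions: LiN(i-Pr)2 (2.1 equiv per 10), THF, −78 to −30 °C; 11 (0.5 equiv), −78 to −10 °C; 1 M HCl
Reagents that add atoms: methyl dodecanoate (11), CCCCCCCCCCCC(=O)OC
Why: In this Harris–Weiler-type dianion Claisen acylation the last-formed, most basic terminal carbanion attacks the ester, and the excess dianion deprotonates the new 1,3-diketone so that it is not attacked a second time.

**Step 5**
Reactants: 6 8-[3,5-bis(benzyloxy)phenyl]octanal; 14 2-allyl-4,4,5,5-tetramethyl-1,3,2-dioxaborolane (allyl-Bpin); 13 2,2-dimethyl-6-(2,4-dioxopentadecyl)-4H-1,3-dioxin-4-one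
Product: 18 (4S)-11-[3,5-bis(benzyloxy)phenyl]undec-1-en-4-yl 2,4-dihydroxy-6-undecylbenzoate, via homoallyl pinacol borate 15 (not isolated), via acylketene 16 (not isolated), via triketo ester 17 (not isolated)
Conditions: 14 (1.1 equiv), (R)-TRIP [(R)-3,3'-bis(2,4,6-triisopropylphenyl)-1,1'-binaphthyl-2,2'-diyl hydrogen phosphate, 5 mol %], PhMe, −30 °C, 24 h; volatiles off in vacuo; 13 (1.1 equiv), PhMe, 110 °C, 1 h; Cs2CO3, MeOH, rt; HCl/MeOH
Reagents that add atoms: allyl-Bpin (14), C=CCB1OC(C)(C)C(C)(C)O1; diketo-dioxinone (13), CCCCCCCCCCCC(=O)CC(=O)CC1=CC(=O)OC(C)(C)O1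
Why: Proposed new method: the first event is a chiral-phosphoric-acid-catalysed allylboration through a closed chair Zimmerman–Traxler transition state, in which the acid proton binds the pseudo-axial boronate oxygen, the phosphoryl oxygen holds the formyl C–H and the triisopropylphenyl walls leave only the Re face of 6 open, which sets the (S)-carbinol; the new part is that its primary product, the O–Bpin borate 15, serves directly as the nucleophile for acylketene 16 released from 13 by retro-hetero-Diels–Alder loss of acetone, with boron binding the acyl oxygen while its alkoxide passes to the ketene carbon through a six-membered pseudopericyclic array (alkoxyboration), backed by a proton relay in which the enolic diketone of 13, the phosphoric acid and each new enol of 17 protonolyse the next B–O bond, the C–O bond at the stereocentre never being broken, after which carbonate-induced C2-to-C7 aldol condensation and dehydration build ring A; the closest known reaction types are the trapping of dioxinone-derived acylketenes by free O–H groups with late aldol aromatisation and the insertion of heterocumulenes into B–O and B–N bonds.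

**Step 6**
Reactants: 18 (4S)-11-[3,5-bis(benzyloxy)phenyl]undec-1-en-4-yl 2,4-dihydroxy-6-undecylbenzoate
Product: 19 (4R)-11-(3,5-dihydroxyphenyl)undecan-4-yl 2,4-dihydroxy-6-undecylbenzoate (target)
Conditions: H2 (1 atm), 10 % Pd/C, EtOAc/EtOH, rt
Reagents that add atoms: none
Why: Heterogeneous catalytic hydrogenation saturates the monosubstituted alkene (allyl becomes n-propyl, which changes the descriptor from S to R by priority only, without touching the stereocentre) and hydrogenolyses both benzyl aryl ethers, while the non-allylic secondary ester and the phenols are inert.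

**Compound list**
1 | 1,3-bis(benzyloxy)-5-(bromomethyl)benzene | BrCc1cc(OCc2ccccc2)cc(OCc2ccccc2)c1 | starting material
2 | 6-bromohex-1-ene | C=CCCCCBr | starting material
3 | hex-5-en-1-ylmagnesium bromide | C=CCCCC[Mg]Br | intermediate
4 | 1,3-bis(benzyloxy)-5-(hept-6-en-1-yl)benzene | C=CCCCCCc1cc(OCc2ccccc2)cc(OCc2ccccc2)c1 | intermediate
5 | carbon monoxide | [C-]#[O+] | starting material
6 | 8-[3,5-bis(benzyloxy)phenyl]octanal | O=CCCCCCCCc1cc(OCc2ccccc2)cc(OCc2ccccc2)c1 | intermediate
7 | 2,2,6-trimethyl-4H-1,3-dioxin-4-one | CC1=CC(=O)OC(C)(C)O1 | starting material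
8 | acetyl chloride | CC(=O)Cl | starting material
9 | lithium 2,2-dimethyl-6-methylidene-1,3-dioxin-4-olate (dienolate of 7) | [Li]OC1=CC(=C)OC(C)(C)O1 | intermediate
10 | 2,2-dimethyl-6-(2-oxopropyl)-4H-1,3-dioxin-4-one | CC(=O)CC1=CC(=O)OC(C)(C)O1 | intermediate
11 | methyl dodecanoate | CCCCCCCCCCCC(=O)OC | starting material
12 | dilithio dianion of 10 | [Li]OC(=C)C=C1C=C(O[Li])OC(C)(C)O1 | intermediate
13 | 2,2-dimethyl-6-(2,4-dioxopentadecyl)-4H-1,3-dioxin-4-one | CCCCCCCCCCCC(=O)CC(=O)CC1=CC(=O)OC(C)(C)O1 | intermediate
14 | 2-allyl-4,4,5,5-tetramethyl-1,3,2-dioxaborolane | C=CCB1OC(C)(C)C(C)(C)O1 | starting material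
15 | 2-{[(4S)-11-[3,5-bis(benzyloxy)phenyl]undec-1-en-4-yl]oxy}-4,4,5,5-tetramethyl-1,3,2-dioxaborolane | CC1(C)OB(O[C@H](CC=C)CCCCCCCc2cc(OCc3ccccc3)cc(OCc3ccccc3)c2)OC1(C)C | intermediate
16 | 3,5,7-trioxooctadec-1-en-1-one (acylketene) | CCCCCCCCCCCC(=O)CC(=O)CC(=O)C=C=O | intermediate
17 | (4S)-11-[3,5-bis(benzyloxy)phenyl]undec-1-en-4-yl 3,5,7-trioxooctadecanoate | CCCCCCCCCCCC(=O)CC(=O)CC(=O)CC(=O)O[C@H](CC=C)CCCCCCCc1cc(OCc2ccccc2)cc(OCc2ccccc2)c1 | intermediate
18 | (4S)-11-[3,5-bis(benzyloxy)phenyl]undec-1-en-4-yl 2,4-dihydroxy-6-undecylbenzoate | CCCCCCCCCCCc1cc(O)cc(O)c1C(=O)O[C@H](CC=C)CCCCCCCc1cc(OCc2ccccc2)cc(OCc2ccccc2)c1 | intermediate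
19 | (4R)-11-(3,5-dihydroxyphenyl)undecan-4-yl 2,4-dihydroxy-6-undecylbenzoate | CCCCCCCCCCCc1cc(O)cc(O)c1C(=O)O[C@H](CCC)CCCCCCCc1cc(O)cc(O)c1 | target

**Step count**
- Total steps: 6. Step 5 counts as one step because it runs in one flask, mainly in toluene, with no work-up or isolation between its stages.
- Longest linear sequence: 4, either 1 → 2 → 5 → 6 or 3 → 4 → 5 → 6.

**Three steps most likely to fail**

Step 5 (the proposed new step). The borate 15 may hand its alkoxide to 16 too slowly. In that case the acylketene closes on its own enol to give a 4-hydroxy-2-pyrone. The enantiomeric excess is also only seen on a hydrolysed aliquot. The fallback sets out from 6 and comes back at 18, and it uses only known chemistry. The same phosphoric-acid-catalysed allylboration of 6 with 14 is worked up with aqueous NaHCO3 and silica gel, which hydrolyses 15. The free alcohol (S)-11-[3,5-bis(benzyloxy)phenyl]undec-1-en-4-ol F1 is isolated and its enantiomeric excess is measured by chiral HPLC. It is then heated with 13 in toluene at 110 °C, where the free O–H group traps 16 in the established way. The resulting 17 is aromatised with Cs2CO3 in MeOH and then HCl to give 18. This costs one extra isolated step.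

Step 4. Proton exchange between the dianion and the product, or attack of liberated LiOMe on the dioxinone, may hold the yield down. The fallback sets out from 10 and comes back at 13. It replaces ester acylation by aldol addition followed by oxidation. Dianion 12 is added to dodecanal at −78 °C; this addition is irreversible at that temperature and produces no acidic product. It gives racemic 6-(4-hydroxy-2-oxopentadecyl)-2,2-dimethyl-4H-1,3-dioxin-4-one F2, whose stereocentre is removed at once by Dess–Martin periodinane oxidation in CH2Cl2 to give 13.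

Step 2. Alkene isomerisation, branched aldehyde or lack of pressure equipment can compromise the hydroformylation. The fallback sets out from 1 and comes back at 6, and it removes one carbon instead of adding one.
- 8-Bromooct-1-ene and Mg give oct-7-en-1-ylmagnesium bromide F3.
- Li2CuCl4-catalysed coupling of this Grignard reagent with 1 gives 1,3-bis(benzyloxy)-5-(non-8-en-1-yl)benzene F4.
- Lemieux–Johnson cleavage (OsO4 catalyst, NaIO4, 2,6-lutidine, dioxane/water) gives 6.

**Further compounds**
F1 | step 5 | (S)-11-[3,5-bis(benzyloxy)phenyl]undec-1-en-4-ol | O[C@H](CC=C)CCCCCCCc1cc(OCc2ccccc2)cc(OCc2ccccc2)c1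
F2 | step 4 | 6-(4-hydroxy-2-oxopentadecyl)-2,2-dimethyl-4H-1,3-dioxin-4-one (racemic) | CCCCCCCCCCCC(O)CC(=O)CC1=CC(=O)OC(C)(C)O1
F3 | step 2 | oct-7-en-1-ylmagnesium bromide | C=CCCCCCC[Mg]Br
F4 | step 2 | 1,3-bis(benzyloxy)-5-(non-8-en-1-yl)benzene | C=CCCCCCCCc1cc(OCc2ccccc2)cc(OCc2ccccc2)c1
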